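**Strategy.** Everything rests on cutting ring A at C4–C5. The exocyclic C4 methylene sits on the ring-fusion carbon C5, which can be made the α-carbon of a temporary C6 ketone in ring B; ring A and its alkene therefore come from adding the C5 carbon of a ring B silyl enol ether across a terminal alkyne tethered to C10. One gold-catalysed 6-exo-dig closure forms C4–C5, ring A, the C4 methylene and the C5 stereocentre. The precursor is a cyclohexene carrying the C5=C6 triisopropylsilyl enol ether, C8 methyl, C9 methyl and ethyl ester (C15), and C10 methyl and pent-4-ynyl. Afterwards C5 is inverted, C6 deoxygenated and C15 joined to the quinone.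

Key step: step 6

Numbering: ring A = C1–C5, C10; ring B = C5–C10; C4 carries the methylene carbon C11, C8 a methyl, C9 a methyl and C15, C10 a methyl. β is the face of the C10 methyl, α the opposite face.

Remark (ring fusion): closure onto the planar enol carbon C5 can only deliver C4 to the face on which the C10 chain stands, so the first ring-A product is taken to be the cis-fused (5β-H) ketone 11; the trans-fused ketone 13 is made from it in step 7.

Remark (catalyst sense): the catalyst pseudoenantiomer that gives (2R,3S)-3 in step 1 is chosen by trial.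

Step 1
Reactants: 1 ethyl 2-methylacetoacetate; 2 (E)-pent-3-en-2-one
Product: 3 ethyl (2R,3S)-2-acetyl-2,3-dimethyl-5-oxohexanoate
Conditions: 9-O-(9-phenanthryl)cupreine or 9-O-(9-phenanthryl)cupreidine (10 mol %, pseudoenantiomer giving the 2R,3S adduct), CH2Cl2, 23 °C
Reagents that add atoms: none
Why: Asymmetric Michael addition of an α-substituted β-keto ester to a β-substituted enone under bifunctional cinchona catalysis (the quinuclidine holds the enolate, the 6'-OH binds the enone), a known way to set adjacent quaternary and tertiary centres; the catalyst-bound enolate face fixes C9 (R), the approach of the (E)-enone fixes C8 (S, methyl syn to the C9 methyl in the later ring), and any minor diastereomer is removed by chromatography at 4.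

Step 2
Reactants: 3 ethyl (2R,3S)-2-acetyl-2,3-dimethyl-5-oxohexanoate
Product: 4 ethyl (1R,6S)-1,2,6-trimethyl-4-oxocyclohex-2-ene-1-carboxylate
Conditions: pyrrolidine (0.3 equiv), AcOH (0.3 equiv), PhMe, 60 °C
Reagents that add atoms: none
Why: Enamine-mediated intramolecular aldol condensation (the ring-closing half of a Robinson annulation): pyrrolidine condenses with the unhindered C6 methyl ketone, the terminal enamine carbon (C5) adds to the acetyl carbonyl C10 and loss of water gives the conjugated ring B enone, while C8 and the quaternary C9 carry no acidic hydrogen and keep their configuration.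

Step 3
Reactants: 4 ethyl (1R,6S)-1,2,6-trimethyl-4-oxocyclohex-2-ene-1-carboxylate; 5 (5-chloropent-1-yn-1-yl)trimethylsilane
Product: 7 ethyl (1R,2S,6S)-1,2,6-trimethyl-4-[(trimethylsilyl)oxy]-2-[5-(trimethylsilyl)pent-4-yn-1-yl]cyclohex-3-ene-1-carboxylate, via Grignard reagent 6 (not isolated)
Conditions: 5, Mg, THF, 65 °C; then 4, CuBr·SMe2 (10 mol %), Me3SiCl, HMPA, THF, −78 → −30 °C
Reagents that add atoms: chlorotrimethylsilane, C[Si](C)(C)Cl
Why: Copper-catalysed, Me3SiCl/HMPA-accelerated conjugate addition of the Grignard reagent: the chain adds axially to C10 on the ester (α) face, anti to the pseudo-axial C9 methyl and trans to the C8 methyl (the normal trans-3,5 and anti-4 preference of cyclohexenones), so C10 becomes S with its methyl cis to the C8 and C9 methyls (adding methyl to a C10-pentynyl enone would give the C10 epimer, and a free alkyne C–H would not survive the organometallic), and Me3SiCl traps the enolate as the regiodefined C5=C6 enol ether.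

Step 4
Reactants: 7 ethyl (1R,2S,6S)-1,2,6-trimethyl-4-[(trimethylsilyl)oxy]-2-[5-(trimethylsilyl)pent-4-yn-1-yl]cyclohex-3-ene-1-carboxylate
Product: 9 ethyl (1R,2S,6S)-1,2,6-trimethyl-4-[(triisopropylsilyl)oxy]-2-[5-(trimethylsilyl)pent-4-yn-1-yl]cyclohex-3-ene-1-carboxylate, via lithium enolate 8 (not isolated)
Conditions: MeLi, THF, 0 °C; then i-Pr3SiOTf, −78 → 0 °C
Reagents that add atoms: triisopropylsilyl trifluoromethanesulfonate, CC(C)[Si](C(C)C)(C(C)C)OS(=O)(=O)C(F)(F)F
Why: Silyl exchange through the regiodefined lithium enolate (Si–O cleavage of the trimethylsilyl enol ether by MeLi, then O-silylation), needed because only the triisopropylsilyl enol ether survives the alkyne unmasking; the hindered ester and the alkynylsilane are inert to one equivalent of MeLi at 0 °C and no stereocentre is touched.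

Step 5
Reactants: 9 ethyl (1R,2S,6S)-1,2,6-trimethyl-4-[(triisopropylsilyl)oxy]-2-[5-(trimethylsilyl)pent-4-yn-1-yl]cyclohex-3-ene-1-carboxylate
Product: 10 ethyl (1R,2S,6S)-1,2,6-trimethyl-2-(pent-4-yn-1-yl)-4-[(triisopropylsilyl)oxy]cyclohex-3-ene-1-carboxylate
Conditions: K2CO3, EtOH, 23 °C
Reagents that add atoms: none
Why: Alkoxide-mediated protodesilylation of the alkynylsilane, whose sp C–Si bond is cleaved far faster than the hindered triisopropylsilyl enol ether or the neopentyl-type ester (ethanol keeps any ester exchange degenerate), which unmasks the terminal alkyne of the cyclisation precursor.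

Step 6
Reactants: 10 ethyl (1R,2S,6S)-1,2,6-trimethyl-2-(pent-4-yn-1-yl)-4-[(triisopropylsilyl)oxy]cyclohex-3-ene-1-carboxylate
Product: 11 ethyl (1R,2S,4aR,8aS)-1,2,8a-trimethyl-5-methylidene-4-oxodecahydronaphthalene-1-carboxylate (cis-fused; 5β-H)
Conditions: [(t-Bu)2(2-biphenylyl)P]Au(NCMe)SbF6 (5 mol %), CH2Cl2/MeOH 10:1, 23 °C
Reagents that add atoms: none
Why: The cationic monovalent gold complex binds the terminal alkyne, the enol ether carbon C5 attacks the internal alkyne carbon C4 anti to gold, and methanol removes the silyl group from the resulting oxocarbenium ion and protonates the vinyl–gold bond, which leaves the C6 ketone and the C4 methylene. The closest known reaction type is the gold-catalysed Conia-ene-type carbocyclisation of silyl enol ethers onto alkynes. Ring A closes in the 6-exo-dig mode (the enol double bond stays outside the new ring); the 7-endo alternative is disfavoured for a terminal alkyne. The new stereocentre C5 is controlled by the tether: C4 can reach the C5 π-face only on the side of C10 that carries the chain, so C4 ends cis to C1 and H5 cis to the C10 methyl (cis-fused, 5β-H) whichever half-chair reacts. The step needs C-alkylation at C5 only, which the regiodefined enol ether from step 3 secures (C7 cannot close a six-membered ring), and a cyclisation faster than protodesilylation, which the quaternary C10 favours (gem-disubstituent effect). The trans ring fusion of the target is deliberately not asked of this step and is set in step 7.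

Step 7
Reactants: 11 ethyl (1R,2S,4aR,8aS)-1,2,8a-trimethyl-5-methylidene-4-oxodecahydronaphthalene-1-carboxylate
Product: 13 ethyl (1R,2S,4aS,8aS)-1,2,8a-trimethyl-5-methylidene-4-oxodecahydronaphthalene-1-carboxylate (trans-fused; 5α-H), via potassium dienolate 12 (not isolated)
Conditions: KN(SiMe3)2 (1.0 equiv), THF, −78 → 0 °C; then inverse addition to AcOH, THF, −78 °C
Reagents that add atoms: none
Why: Equilibration to the extended potassium enolate (C6–O−, C5=C6 conjugated with C4=C11) erases C5, and kinetic C-protonation at the α-carbon (deconjugative protonation of a dienolate) re-creates it: the planar dienolate holds rings A and B in the half-chair in which the C10 methyl stands axially over the β face of C5, so the proton should enter from the α face, axial to both rings, to give the trans-fused ketone, which is expected to be the less stable epimer (1,3-diaxial C8 and C10 methyls) and is therefore quenched cold and carried on crude at once.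

Step 8
Reactants: 13 ethyl (1R,2S,4aS,8aS)-1,2,8a-trimethyl-5-methylidene-4-oxodecahydronaphthalene-1-carboxylate
Product: 14 [(1R,2S,4R,4aS,8aS)-4-hydroxy-1,2,8a-trimethyl-5-methylidenedecahydronaphthalen-1-yl]methanol
Conditions: LiAlH4, THF, −78 → 60 °C
Reagents that add atoms: none
Why: Hydride reduction: the C6 ketone is reduced at low temperature before it can enolise, which locks the C5 configuration (hydride should enter from the open α face because the axial C8 and C10 methyls screen the β face, giving the 6β carbinol, whose configuration is irrelevant later), and the hindered ester is reduced on warming to the C15 primary alcohol.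

Step 9
Reactants: 14 [(1R,2S,4R,4aS,8aS)-4-hydroxy-1,2,8a-trimethyl-5-methylidenedecahydronaphthalen-1-yl]methanol
Product: 15 (1R,2S,4R,4aS,8aS)-4-hydroxy-1,2,8a-trimethyl-5-methylidenedecahydronaphthalene-1-carbaldehyde
Conditions: TEMPO (0.2 equiv), PhI(OAc)2, CH2Cl2, 23 °C
Reagents that add atoms: none
Why: Oxoammonium (TEMPO/PhI(OAc)2) oxidation, selective for the primary alcohol over the axial, doubly flanked secondary C6 alcohol; the aldehyde has no α-hydrogen (C9 is quaternary) and the C6–OH on the opposite face cannot close a lactol.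

Step 10
Reactants: 15 (1R,2S,4R,4aS,8aS)-4-hydroxy-1,2,8a-trimethyl-5-methylidenedecahydronaphthalene-1-carbaldehyde; 16 1,2,4,5-tetramethoxybenzene
Product: 18 [(1R,2S,4R,4aS,8aS)-4-hydroxy-1,2,8a-trimethyl-5-methylidenedecahydronaphthalen-1-yl](2,3,5,6-tetramethoxyphenyl)methanol (both carbinol epimers), via aryllithium 17 (not isolated)
Conditions: 16, n-BuLi, THF, 0 °C; then 15, −78 → 0 °C
Reagents that add atoms: none
Why: Ortho-lithiation of 16 between two methoxy groups, then 1,2-addition of the aryllithium to the non-enolisable neopentyl aldehyde (one further equivalent is consumed by the free C6–OH); the new carbinol centre is removed in step 12, so both epimers are carried on.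

Step 11
Reactants: 18 [(1R,2S,4R,4aS,8aS)-4-hydroxy-1,2,8a-trimethyl-5-methylidenedecahydronaphthalen-1-yl](2,3,5,6-tetramethoxyphenyl)methanol
Product: 19 O-{[(1R,2S,4R,4aS,8aS)-1,2,8a-trimethyl-5-methylidene-4-{[(methylsulfanyl)carbonothioyl]oxy}decahydronaphthalen-1-yl](2,3,5,6-tetramethoxyphenyl)methyl} S-methyl carbonodithioate (bis-xanthate)
Conditions: NaH, imidazole (cat.), CS2, THF, 0 → 23 °C; then MeI
Reagents that add atoms: carbon disulfide, S=C=S; iodomethane, CI
Why: Xanthate formation (alkoxide addition to CS2, then S-methylation), in which the small linear electrophile tolerates both hindered secondary alkoxides; no bond at a stereocentre that is kept is broken.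

Step 12
Reactants: 19 bis-xanthate
Product: 20 3-{[(1R,2S,4aS,8aS)-1,2,8a-trimethyl-5-methylidenedecahydronaphthalen-1-yl]methyl}-1,2,4,5-tetramethoxybenzene
Conditions: Bu3SnH, AIBN, PhMe, 110 °C
Reagents that add atoms: none
Why: Barton–McCombie radical deoxygenation of both xanthates in one operation (C6–O and C15–O each become C–H); the secondary C6 radical and the benzylic C15 radical are reduced by Bu3SnH, kept concentrated so that hydrogen transfer outruns any addition to the C4 methylene, and C5, C8, C9 and C10 are untouched.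

Step 13
Reactants: 20 3-{[(1R,2S,4aS,8aS)-1,2,8a-trimethyl-5-methylidenedecahydronaphthalen-1-yl]methyl}-1,2,4,5-tetramethoxybenzene
Product: 21 2,5-dimethoxy-3-{[(1R,2S,4aS,8aS)-1,2,8a-trimethyl-5-methylidenedecahydronaphthalen-1-yl]methyl}cyclohexa-2,5-diene-1,4-dione
Conditions: (NH4)2Ce(NO3)6, MeCN/H2O, 0 °C
Reagents that add atoms: water, O
Why: Oxidative demethylation of the electron-rich tetramethoxyarene by the tetravalent cerium salt (two one-electron oxidations, attack of water, loss of methanol) should give the 2,5-dimethoxy-1,4-benzoquinone, the isolated 1,1-disubstituted alkene being inert to this oxidant at 0 °C.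

Step 14
Reactants: 21 2,5-dimethoxy-3-{[(1R,2S,4aS,8aS)-1,2,8a-trimethyl-5-methylidenedecahydronaphthalen-1-yl]methyl}cyclohexa-2,5-diene-1,4-dione
Product: 22 2-hydroxy-5-methoxy-3-{[(1R,2S,4aS,8aS)-1,2,8a-trimethyl-5-methylidenedecahydronaphthalen-1-yl]methyl}cyclohexa-2,5-diene-1,4-dione (target)
Conditions: KOH, MeOH/H2O, 23 °C; then aq HCl
Reagents that add atoms: potassium hydroxide, [K+].[OH-]
Why: Addition–elimination of hydroxide at the vinylogous ester carbon next to the bulky alkyl group, whose methoxy group is twisted out of conjugation and is the more labile one in 3-alkyl-2,5-dimethoxyquinones; the hydroxyquinone anion formed resists a second exchange, so acidification should give the 2-hydroxy-5-methoxy quinone.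

**Compound list**

1 | ethyl 2-methylacetoacetate | CCOC(=O)C(C)C(C)=O | starting material
2 | (E)-pent-3-en-2-one | C/C=C/C(C)=O | starting material
3 | ethyl (2R,3S)-2-acetyl-2,3-dimethyl-5-oxohexanoate | CC(=O)C[C@H](C)[C@@](C(C)=O)(C)C(=O)OCC | intermediate
4 | ethyl (1R,6S)-1,2,6-trimethyl-4-oxocyclohex-2-ene-1-carboxylate | CC1=CC(=O)C[C@H](C)[C@@]1(C)C(=O)OCC | intermediate
5 | (5-chloropent-1-yn-1-yl)trimethylsilane | C[Si](C)(C)C#CCCCCl | starting material
6 | [5-(trimethylsilyl)pent-4-yn-1-yl]magnesium chloride | C[Si](C)(C)C#CCCC[Mg]Cl | intermediate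
7 | ethyl (1R,2S,6S)-1,2,6-trimethyl-4-[(trimethylsilyl)oxy]-2-[5-(trimethylsilyl)pent-4-yn-1-yl]cyclohex-3-ene-1-carboxylate | C[Si](C)(C)C#CCCC[C@@]1(C)C=C(O[Si](C)(C)C)C[C@H](C)[C@@]1(C)C(=O)OCC | intermediate
8 | lithium (3S,4R,5S)-4-(ethoxycarbonyl)-3,4,5-trimethyl-3-[5-(trimethylsilyl)pent-4-yn-1-yl]cyclohex-1-en-1-olate | C[Si](C)(C)C#CCCC[C@@]1(C)C=C(O[Li])C[C@H](C)[C@@]1(C)C(=O)OCC | intermediate
9 | ethyl (1R,2S,6S)-1,2,6-trimethyl-4-[(triisopropylsilyl)oxy]-2-[5-(trimethylsilyl)pent-4-yn-1-yl]cyclohex-3-ene-1-carboxylate | C[Si](C)(C)C#CCCC[C@@]1(C)C=C(O[Si](C(C)C)(C(C)C)C(C)C)C[C@H](C)[C@@]1(C)C(=O)OCC | intermediate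
10 | ethyl (1R,2S,6S)-1,2,6-trimethyl-2-(pent-4-yn-1-yl)-4-[(triisopropylsilyl)oxy]cyclohex-3-ene-1-carboxylate (key-step precursor) | C#CCCC[C@@]1(C)C=C(O[Si](C(C)C)(C(C)C)C(C)C)C[C@H](C)[C@@]1(C)C(=O)OCC | intermediate
11 | ethyl (1R,2S,4aR,8aS)-1,2,8a-trimethyl-5-methylidene-4-oxodecahydronaphthalene-1-carboxylate (cis-fused, 5β-H) | C=C1CCC[C@@]2(C)[C@@H]1C(=O)C[C@H](C)[C@@]2(C)C(=O)OCC | intermediate
12 | potassium (3S,4R,4aS)-4-(ethoxycarbonyl)-3,4,4a-trimethyl-8-methylidene-2,3,4,4a,5,6,7,8-octahydronaphthalen-1-olate | C=C1CCC[C@@]2(C)C1=C(O[K])C[C@H](C)[C@@]2(C)C(=O)OCC | intermediate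
13 | ethyl (1R,2S,4aS,8aS)-1,2,8a-trimethyl-5-methylidene-4-oxodecahydronaphthalene-1-carboxylate (trans-fused, 5α-H) | C=C1CCC[C@@]2(C)[C@H]1C(=O)C[C@H](C)[C@@]2(C)C(=O)OCC | intermediate
14 | [(1R,2S,4R,4aS,8aS)-4-hydroxy-1,2,8a-trimethyl-5-methylidenedecahydronaphthalen-1-yl]methanol | C=C1CCC[C@@]2(C)[C@H]1[C@H](O)C[C@H](C)[C@@]2(C)CO | intermediate
15 | (1R,2S,4R,4aS,8aS)-4-hydroxy-1,2,8a-trimethyl-5-methylidenedecahydronaphthalene-1-carbaldehyde | C=C1CCC[C@@]2(C)[C@H]1[C@H](O)C[C@H](C)[C@@]2(C)C=O | intermediate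
16 | 1,2,4,5-tetramethoxybenzene | COc1cc(OC)c(OC)cc1OC | starting material
17 | (2,3,5,6-tetramethoxyphenyl)lithium | [Li]c1c(OC)c(OC)cc(OC)c1OC | intermediate
18 | [(1R,2S,4R,4aS,8aS)-4-hydroxy-1,2,8a-trimethyl-5-methylidenedecahydronaphthalen-1-yl](2,3,5,6-tetramethoxyphenyl)methanol (both carbinol epimers) | C=C1CCC[C@@]2(C)[C@H]1[C@H](O)C[C@H](C)[C@@]2(C)C(O)c1c(OC)c(OC)cc(OC)c1OC | intermediate
19 | O-{[(1R,2S,4R,4aS,8aS)-1,2,8a-trimethyl-5-methylidene-4-{[(methylsulfanyl)carbonothioyl]oxy}decahydronaphthalen-1-yl](2,3,5,6-tetramethoxyphenyl)methyl} S-methyl carbonodithioate | C=C1CCC[C@@]2(C)[C@H]1[C@H](OC(=S)SC)C[C@H](C)[C@@]2(C)C(OC(=S)SC)c1c(OC)c(OC)cc(OC)c1OC | intermediate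
20 | 3-{[(1R,2S,4aS,8aS)-1,2,8a-trimethyl-5-methylidenedecahydronaphthalen-1-yl]methyl}-1,2,4,5-tetramethoxybenzene | C=C1CCC[C@@]2(C)[C@H]1CC[C@H](C)[C@@]2(C)Cc1c(OC)c(OC)cc(OC)c1OC | intermediate
21 | 2,5-dimethoxy-3-{[(1R,2S,4aS,8aS)-1,2,8a-trimethyl-5-methylidenedecahydronaphthalen-1-yl]methyl}cyclohexa-2,5-diene-1,4-dione | C=C1CCC[C@@]2(C)[C@H]1CC[C@H](C)[C@@]2(C)CC1=C(OC)C(=O)C=C(OC)C1=O | intermediate
22 | 2-hydroxy-5-methoxy-3-{[(1R,2S,4aS,8aS)-1,2,8a-trimethyl-5-methylidenedecahydronaphthalen-1-yl]methyl}cyclohexa-2,5-diene-1,4-dione | C=C1CCC[C@@]2(C)[C@H]1CC[C@H](C)[C@@]2(C)CC1=C(O)C(=O)C=C(OC)C1=O | target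

**Step count and risks**

Total step count: 14. Longest linear sequence: 14 steps (1 and 2 to 22); 5 and 16 enter as commercial side components.

Steps most likely to fail:

Step 7. The cis ketone may not equilibrate fully to the extended enolate (the C7 enolate then returns 11), the proton may enter partly on the β face or at C11, and the kinetically formed trans ketone may re-enolise during isolation (return to the cis epimer or migration of the alkene into conjugation). The fallback sets out from 11 and comes back at 14.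
- The extended enolate (KN(SiMe3)2, THF) is O-acetylated with Ac2O to the storable dienyl acetate ethyl (1R,2S,8aS)-4-(acetyloxy)-1,2,8a-trimethyl-5-methylidene-1,2,3,5,6,7,8,8a-octahydronaphthalene-1-carboxylate F1.
- NaBH4 in EtOH/THF at 0 °C cleaves the enol ester and reduces the β,γ-unsaturated ketone in the same flask as soon as C5 is protonated, so that 13 never accumulates. This gives ethyl (1R,2S,4R,4aS,8aS)-4-hydroxy-1,2,8a-trimethyl-5-methylidenedecahydronaphthalene-1-carboxylate F2.
- LiAlH4 (THF, 60 °C) reduces the ester of F2 and the route is rejoined at 14.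

Step 3. Conjugate addition at a β,β-disubstituted carbon next to a quaternary centre may stall, leaving enone or giving 1,2-addition. The fallback sets out from 4 and comes back at 10.
- Bu3SnCH2CH=CH2 and i-Pr3SiOTf (CH2Cl2, −78 °C; silyl triflate-promoted conjugate allylation of the Hosomi–Sakurai type, much less sensitive to crowding, same α-face delivery) give directly ethyl (1R,2S,6S)-1,2,6-trimethyl-2-(prop-2-en-1-yl)-4-[(triisopropylsilyl)oxy]cyclohex-3-ene-1-carboxylate F3.
- Hydroboration of the terminal alkene with 9-BBN and oxidation with NaBO3 give ethyl (1R,2S,6S)-2-(3-hydroxypropyl)-1,2,6-trimethyl-4-[(triisopropylsilyl)oxy]cyclohex-3-ene-1-carboxylate F4.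
- I2/PPh3/imidazole gives ethyl (1R,2S,6S)-2-(3-iodopropyl)-1,2,6-trimethyl-4-[(triisopropylsilyl)oxy]cyclohex-3-ene-1-carboxylate F5.
- Displacement with LiC≡CH·H2NCH2CH2NH2 in DMSO gives 10.

Step 1. The weakly acidic acyclic keto ester may add slowly and with insufficient control of the C8/C9 relationship or of the absolute sense. The fallback sets out from 1 and 2 and comes back at 4.
- KOt-Bu (5 mol %) in t-BuOH gives the racemic diastereomer mixture ethyl 2-acetyl-2,3-dimethyl-5-oxohexanoate F6.
- Pyrrolidine/AcOH closes the ring as in step 2, and the cis-dimethyl diastereomer is separated on silica as racemic ethyl (1R,6S)-1,2,6-trimethyl-4-oxocyclohex-2-ene-1-carboxylate F7.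
- Preparative HPLC on a cellulose tris(3,5-dimethylphenylcarbamate) phase resolves F7; the (1R,6S) enantiomer is 4.

Further compounds
F1 | step 7 | ethyl (1R,2S,8aS)-4-(acetyloxy)-1,2,8a-trimethyl-5-methylidene-1,2,3,5,6,7,8,8a-octahydronaphthalene-1-carboxylate | C=C1CCC[C@@]2(C)C1=C(OC(C)=O)C[C@H](C)[C@@]2(C)C(=O)OCC
F2 | step 7 | ethyl (1R,2S,4R,4aS,8aS)-4-hydroxy-1,2,8a-trimethyl-5-methylidenedecahydronaphthalene-1-carboxylate | C=C1CCC[C@@]2(C)[C@H]1[C@H](O)C[C@H](C)[C@@]2(C)C(=O)OCC
F3 | step 3 | ethyl (1R,2S,6S)-1,2,6-trimethyl-2-(prop-2-en-1-yl)-4-[(triisopropylsilyl)oxy]cyclohex-3-ene-1-carboxylate | C=CC[C@@]1(C)C=C(O[Si](C(C)C)(C(C)C)C(C)C)C[C@H](C)[C@@]1(C)C(=O)OCC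
F4 | step 3 | ethyl (1R,2S,6S)-2-(3-hydroxypropyl)-1,2,6-trimethyl-4-[(triisopropylsilyl)oxy]cyclohex-3-ene-1-carboxylate | OCCC[C@@]1(C)C=C(O[Si](C(C)C)(C(C)C)C(C)C)C[C@H](C)[C@@]1(C)C(=O)OCC
F5 | step 3 | ethyl (1R,2S,6S)-2-(3-iodopropyl)-1,2,6-trimethyl-4-[(triisopropylsilyl)oxy]cyclohex-3-ene-1-carboxylate | ICCC[C@@]1(C)C=C(O[Si](C(C)C)(C(C)C)C(C)C)C[C@H](C)[C@@]1(C)C(=O)OCC
F6 | step 1 | ethyl 2-acetyl-2,3-dimethyl-5-oxohexanoate (racemic diastereomer mixture) | CC(=O)CC(C)C(C)(C(C)=O)C(=O)OCC
F7 | step 1 | racemic ethyl (1R,6S)-1,2,6-trimethyl-4-oxocyclohex-2-ene-1-carboxylate | CC1=CC(=O)C[C@H](C)[C@@]1(C)C(=O)OCC.CC1=CC(=O)C[C@@H](C)[C@]1(C)C(=O)OCC
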